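**Retrosynthetic overview** (ent-gibberellane numbering)
1. Feature used: C5 is the hub of three α-carboxy carbons (C4–C19, C6–C7, C10–C20). H5, C20, H9, C15 and C7 all lie on one face of ring B, so A/B and B/C are both cis and syn (a U-shaped hydrofluorene). Without C18, ring A is the Cs-symmetric C10–C5–C4 allyl anion of a cyclohexene-1,3-dicarboxylate.
2. Ring D comes last. C13–C16 arises from a samarium-ketyl 1,2-vinyl shift that spends the strain of an allene/enone [2+2] adduct (C8–C15, C14–C16) formed on the outer face of ring C.
3. Ring B is zipped between the finished rings A and C by a 5-exo Michael addition C6→C5, followed by MeI on the C4 enolate. C5, C6 and C4 are set in one event.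
4. H9 is the less stable epimer and is installed before ring B exists. A CBS-set C14–O centre is converted by a suprafacial retro-ene hydrogen transfer from C14 to C9.
5. C9–C10 and quaternary C10 come from an enantioselective vinylic substitution of a 3-chloro-2-(CH2CO2Me)cyclohexenone (ring C) by the ring-A allyl anion. Ring order: A and C first, then B, then D.

Key step: step 5

Remark: the SMILES is read as written. The C10 carboxyl (C20) is cis to H5 and H9, so C10 is inverted relative to the usual A/B-trans gibberellin series, and the route is planned for exactly this configuration. β = the face of ring B that carries H5, H9, C7, C15 and C20. TMSE = 2-(trimethylsilyl)ethyl.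

Step 1
Reactants: 1 dimethyl (E)-pent-2-enedioate (dimethyl glutaconate); 2 2-(trimethylsilyl)ethanol
Product: 3 bis-TMSE (E)-pent-2-enedioate
Conditions: Ti(Oi-Pr)4 (10 mol %), 2 (2.5 equiv), toluene, 110 °C, MeOH distilled off
Reagents that add atoms: none
Why: Titanate-catalysed transesterification, pulled by removal of methanol, should exchange both esters; TMSE is chosen because fluoride later attacks silicon and not the hindered C19/C20 carbonyls, which leaves the C7 methyl ester untouched.

Step 2
Reactants: 3 bis-TMSE (E)-pent-2-enedioate; 4 1,3-dibromopropane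
Product: 5 bis-TMSE cyclohex-1-ene-1,3-dicarboxylate (ring A; racemic and labile C10–H; C5=C4)
Conditions: NaH (2.2 equiv), THF–DMF, 0 to 50 °C
Reagents that add atoms: none
Why: Double alkylation of a stabilised carbanion ([3+3] annulation): the glutaconate anion is alkylated at its α-carbon, and the regenerated allyl anion should close through its γ-terminus (6-exo-tet) faster than through α (4-exo-tet), giving the conjugated cyclohexene diester whose C10–H centre needs no control.

Step 3
Reactants: 6 cyclohexane-1,3-dione; 7 methyl bromoacetate
Product: 8 methyl 2-(2,6-dioxocyclohexyl)acetate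
Conditions: KOH (1.0 equiv), MeOH–H2O, rt to 50 °C
Reagents that add atoms: none
Why: C-alkylation of the ambident dione enolate by an activated halide in protic medium, where hydrogen bonding to oxygen favours attack through carbon; no stereocentre is formed.

Step 4
Reactants: 8 methyl 2-(2,6-dioxocyclohexyl)acetate
Product: 9 methyl 2-(2-chloro-6-oxocyclohex-1-en-1-yl)acetate (ring C; C9–Cl, C8 arm C6–C7, C14=O)
Conditions: (COCl)2 (1.2 equiv), DMF (cat.), CH2Cl2, 0 °C to rt
Reagents that add atoms: oxalyl chloride ClC(=O)C(=O)Cl
Why: Vilsmeier-type activation turns the vinylogous acid into the vinylogous acid chloride (β-chloro enone); the two carbonyls of 8 are equivalent, so only one product can form.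

Step 5
Reactants: 5 bis-TMSE cyclohex-1-ene-1,3-dicarboxylate; 9 methyl 2-(2-chloro-6-oxocyclohex-1-en-1-yl)acetate
Product: 10 bis-TMSE (3R)-3-[2-(2-methoxy-2-oxoethyl)-3-oxocyclohex-1-en-1-yl]cyclohex-1-ene-1,3-dicarboxylate
Conditions: N-(9-anthracenylmethyl)-O-allylcinchonidinium bromide or its cinchonine-derived pseudo-enantiomer (10 mol %, series chosen for the R product), Cs2CO3 (1.5 equiv), toluene–CHCl3, −20 °C
Reagents that add atoms: none
Why: Proposed new method: Cs2CO3 deprotonates 5 (a vinylogous malonate) to the planar, Cs-symmetric C10–C5–C4 allyl anion, which as its chiral ammonium ion pair adds through one terminus to the β-carbon C9 of 9 and expels chloride (addition–elimination, nucleophilic vinylic substitution), forming the C9–C10 bond; no ring is closed. The closest known reaction type is the phase-transfer-catalysed enantioselective vinylic substitution of β-halo enones by cyclic β-keto esters, which also builds an ester-bearing quaternary carbon on an enone β-carbon; new here are the vinylogous diester nucleophile and the 2-substituted cyclic electrophile. C10, the only new stereocentre, is controlled by the catalyst, which must tell apart the two enantiotopic termini and faces of the anion. Regioselectivity needs no control, because attack through C10 or C4 gives the same constitution, and the product has no C10–H left, so it can neither racemise nor react twice. Chemoselectivity rests on acidity and softness: 5 is far more acidic than the CH2CO2Me arm and the γ-CH2 of 9, and the soft anion leaves the ester carbonyls alone. The temporary C14 carbonyl turns the otherwise dissonant C9–C10 bond into an ordinary 1,5-dicarbonyl (C20/C14) connection and joins 17 of the 20 skeletal carbons from two achiral rings.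

Step 6
Reactants: 10 vinylic substitution product
Product: 11 bis-TMSE (3R)-3-[(3S)-3-hydroxy-2-(2-methoxy-2-oxoethyl)cyclohex-1-en-1-yl]cyclohex-1-ene-1,3-dicarboxylate (14S, OH on the α face of ring C)
Conditions: (R)-Me-CBS oxazaborolidine (20 mol %), catecholborane (1.5 equiv), toluene, −78 °C; neutral work-up, used at once
Reagents that add atoms: none
Why: Corey–Bakshi–Shibata 1,2-reduction: the catalyst reads the fully substituted alkene carbon C8 as the large and C13H2 as the small group, so the (R)-oxazaborolidine should give the (14S)-alcohol under reagent control whatever the bias of C10, catecholborane at low temperature spares the enoate and esters, and the neutral work-up keeps the γ-hydroxy ester from lactonising.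

Step 7
Reactants: 11 (14S)-allylic alcohol
Product: 13 bis-TMSE (3R)-3-[(1R)-2-(2-methoxy-2-oxoethyl)cyclohex-2-en-1-yl]cyclohex-1-ene-1,3-dicarboxylate (H9 β; C8=C14), via allylic diazene 12 (not isolated)
Conditions: NBSH, PPh3, DEAD, N-methylmorpholine, −30 °C, then 23 °C
Reagents that add atoms: 2-nitrobenzenesulfonohydrazide (NBSH) NNS(=O)(=O)c1ccccc1[N+](=O)[O-] (N2 unit of 12 only)
Why: Mitsunobu displacement by NBSH inverts C14, loss of the sulfinic acid gives the allylic diazene, and its retro-ene (1,5-sigmatropic) loss of N2 hands the hydrogen to C9 on the very face that carried nitrogen, which fixes H9 cis to C20 (the less stable arrangement) by stereospecific chirality transfer and moves the alkene to C8=C14.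

Step 8
Reactants: 13 bicyclohexenyl triester
Product: 15 tricyclic triester (rings A/B cis; 8(14)-ene; 5β-H 9β-H 6β-CO2Me 10β-CO2TMSE 4β-Me 4α-CO2TMSE), via lithium ester enolate 14 (not isolated)
Conditions: LDA (1.05 equiv), THF, −78 to −40 °C; MeI (3 equiv), DMPU, −78 to −20 °C
Reagents that add atoms: iodomethane CI; lithium diisopropylamide [Li+].CC(C)[N-]C(C)C (lithium of 14 only)
Why: Tandem intramolecular Michael addition/enolate alkylation: C6–H2 is the only enolisable position of 13, its lithium dienolate attacks C5 through its α-carbon in a 5-exo-trig closure that can only reach the ring-A face carrying C9 (A/B cis, H5 β) with ester C7 turned to the convex β face, and MeI then meets the regiospecifically formed C4 enolate from the outer β face of the U-shaped tricycle because the inner face is covered by C6 and ring C.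

Step 9
Reactants: 15 tricyclic triester
Product: 16 tricyclic enone (13-oxo-8(14)-ene; other centres as in 15)
Conditions: Rh2(cap)4 (1 mol %), t-BuOOH (70 % aq, 6 equiv), DCE, 40 °C
Reagents that add atoms: tert-butyl hydroperoxide CC(C)(C)OO
Why: Dirhodium caprolactamate/t-BuOOH allylic oxidation (tert-butylperoxy radical chain) should attack the only allylic CH2, C13, since the other allylic hydrogens (C9–H, C6–H) are tertiary and crowded, and the near-neutral medium should spare the epimerisable C9, while C6 can at most settle in its preferred β-ester form.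

Step 10
Reactants: 16 tricyclic enone; 17 propadiene (allene)
Product: 18 allene photoadduct (cyclobutane C8–C15–C16–C14 on the β face; 16-methylene next to C14; 13-ketone)
Conditions: hν (Hg lamp, Pyrex, λ > 300 nm), 17 (excess), CH2Cl2, −78 °C
Reagents that add atoms: none
Why: Enone–allene [2+2] photocycloaddition: the triplet enone should bond C8 to a CH2 terminus and C14 to the central allene carbon (head-to-head) on the outer β face, because only a new bond cis to H9 gives the cis five/six junction and the inner face is blocked by ring A, which sets quaternary C8 and C14.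

Step 11
Reactants: 18 allene photoadduct
Product: 19 bis-TMSE ester of the target (13-hydroxy-16-methylene bicyclo[3.2.1]octane rings C/D)
Conditions: SmI2 (4 equiv), HMPA, t-BuOH, THF, 0 °C to rt
Reagents that add atoms: none
Why: Samarium-ketyl radical rearrangement (3-exo attack of the C13 ketyl on C16, then cleavage of the strained C14–C16 bond, a 1,2-vinyl shift of the homoallyl/cyclopropylcarbinyl type) followed by reduction and protonation of the C14 radical should turn the bicyclo[4.2.0]octanone into the bridgehead carbinol, C13 being fixed because C16 can only bridge on the β face.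

Step 12
Reactants: 19 bis-TMSE ester
Product: 20 target (7-methyl ester, 19,20-diacid)
Conditions: TBAF (6 equiv), THF, rt; cold 0.5 M HCl to pH 3
Reagents that add atoms: none
Why: Fluoride-induced β-elimination of both TMSE esters (attack at silicon, loss of ethene) frees the hindered C19 and C20 acids without hydroxide or strong acid, so the C7 methyl ester, the tertiary allylic alcohol, the exocyclic alkene and all stereocentres should stay as they are.

**Compound list**
1 | dimethyl (E)-pent-2-enedioate | COC(=O)C/C=C/C(=O)OC | starting material
2 | 2-(trimethylsilyl)ethanol | C[Si](C)(C)CCO | starting material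
3 | bis-TMSE (E)-pent-2-enedioate | C[Si](C)(C)CCOC(=O)C/C=C/C(=O)OCC[Si](C)(C)C | intermediate
4 | 1,3-dibromopropane | BrCCCBr | starting material
5 | bis-TMSE cyclohex-1-ene-1,3-dicarboxylate (racemic) | C[Si](C)(C)CCOC(=O)C1CCCC(C(=O)OCC[Si](C)(C)C)=C1 | intermediate
6 | cyclohexane-1,3-dione | O=C1CCCC(=O)C1 | starting material
7 | methyl bromoacetate | COC(=O)CBr | starting material
8 | methyl 2-(2,6-dioxocyclohexyl)acetate | COC(=O)CC1C(=O)CCCC1=O | intermediate
9 | methyl 2-(2-chloro-6-oxocyclohex-1-en-1-yl)acetate | COC(=O)CC1=C(Cl)CCCC1=O | intermediate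
10 | (10R) vinylic substitution product | COC(=O)CC1=C(CCCC1=O)[C@@]1(C(=O)OCC[Si](C)(C)C)CCCC(C(=O)OCC[Si](C)(C)C)=C1 | intermediate
11 | (10R,14S)-allylic alcohol | COC(=O)CC1=C(CCC[C@@H]1O)[C@@]1(C(=O)OCC[Si](C)(C)C)CCCC(C(=O)OCC[Si](C)(C)C)=C1 | intermediate
12 | allylic diazene (N on the β face at C14) | COC(=O)CC1=C(CCC[C@H]1N=N)[C@@]1(C(=O)OCC[Si](C)(C)C)CCCC(C(=O)OCC[Si](C)(C)C)=C1 | intermediate
13 | (9R,10R)-bicyclohexenyl triester | COC(=O)CC1=CCCC[C@H]1[C@@]1(C(=O)OCC[Si](C)(C)C)CCCC(C(=O)OCC[Si](C)(C)C)=C1 | intermediate
14 | lithium C4 ester enolate of the tricycle | C1CC[C@@H]2C(=C1)[C@@H](C(=O)OC)[C@H]1[C@]2(C(=O)OCC[Si](C)(C)C)CCCC1=C([O-])OCC[Si](C)(C)C.[Li+] | intermediate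
15 | tricyclic triester, 8(14)-ene | C1CC[C@@H]2C(=C1)[C@@H](C(=O)OC)[C@H]1[C@]2(C(=O)OCC[Si](C)(C)C)CCC[C@@]1(C)C(=O)OCC[Si](C)(C)C | intermediate
16 | tricyclic enone | O=C1CC[C@@H]2C(=C1)[C@@H](C(=O)OC)[C@H]1[C@]2(C(=O)OCC[Si](C)(C)C)CCC[C@@]1(C)C(=O)OCC[Si](C)(C)C | intermediate
17 | propadiene | C=C=C | starting material
18 | allene photoadduct | C=C1C[C@]23[C@H]1C(=O)CC[C@H]2[C@@]1(C(=O)OCC[Si](C)(C)C)CCC[C@@](C)(C(=O)OCC[Si](C)(C)C)[C@H]1[C@@H]3C(=O)OC | intermediate
19 | bis-TMSE ester of the target | C=C1C[C@]23C[C@@]1(O)CC[C@H]2[C@@]1(C(=O)OCC[Si](C)(C)C)CCC[C@@](C)(C(=O)OCC[Si](C)(C)C)[C@H]1[C@@H]3C(=O)OC | intermediate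
20 | target | C=C1C[C@]23C[C@@]1(O)CC[C@H]2[C@@]1(C(=O)O)CCC[C@@](C)(C(=O)O)[C@H]1[C@@H]3C(=O)OC | target

Total steps: 12. Longest linear sequence: 10 (steps 3–12 from cyclohexane-1,3-dione, or steps 1, 2 and 5–12 from dimethyl glutaconate).

**Steps most likely to fail**

Step 5 (Proposed new method). The ion pair may discriminate weakly between the two enantiotopic termini of the allyl anion. Addition to the hindered β-carbon may also be slow.
The fallback sets out from 5 and 9 and returns at 11.
- Plain addition–elimination with NaH in THF–DMF, known for stabilised carbanions and 3-chloro enones, would give the racemic substitution product F1.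
- The (R)-CBS/catecholborane reduction of step 6 is reagent-controlled at C14. It would convert the two enantiomers into two diastereomeric allylic alcohols, 11 and the (10S,14S)-alcohol F2.
- These are separated by chromatography, so C10 is resolved by a centre that the route needs anyway.

Step 7. The crowded C14 oxyphosphonium ion may be captured by the neighbouring C7 ester (lactonisation), or may eliminate, before NBSH displaces it.
The fallback sets out from 11 and returns at 13.
- Alcohol 11 is lactonised on purpose (PPTS, benzene) to the allylic γ-lactone F3.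
- Palladium-catalysed hydrogenolysis with formate (Pd2(dba)3, PBu3, HCO2H/Et3N, dioxane) ionises anti to the α C14–O bond. It transfers hydride from palladium to the more substituted terminus C9 on the β face, giving the 8(14)-ene C7 acid F4 with the same H9.
- Methylation of F4 (TMSCHN2, or MeI/K2CO3) gives 13.

Step 8. The C6 enolate may attack the C20 ester (Claisen closure, also five-membered). The strained Michael closure may revert. Proton exchange may shift the anion to C6 before methylation.
The fallback sets out from 13 and returns at 15.
- O-silylation (LDA, TMSCl, −78 °C) gives the silyl ketene acetal F5.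
- An intramolecular Mukaiyama–Michael addition (cat. Tf2NH, CH2Cl2, −78 °C) closes ring B under non-basic conditions, in which acyl attack is not open. Aqueous work-up gives the C4–H tricyclic triester F6.
- Separate methylation through the C4/C6 bis-enolate (LDA 2.2 equiv, MeI 1 equiv), in which the less stabilised C4 enolate reacts first and from the outer face, gives 15.

**Further compounds**
F1 | step 5 | racemic vinylic substitution product | COC(=O)CC1=C(CCCC1=O)C1(C(=O)OCC[Si](C)(C)C)CCCC(C(=O)OCC[Si](C)(C)C)=C1
F2 | step 5 | (10S,14S)-allylic alcohol | COC(=O)CC1=C(CCC[C@@H]1O)[C@]1(C(=O)OCC[Si](C)(C)C)CCCC(C(=O)OCC[Si](C)(C)C)=C1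
F3 | step 7 | allylic γ-lactone (C7–O–C14) | O=C1CC2=C(CCC[C@@H]2O1)[C@@]1(C(=O)OCC[Si](C)(C)C)CCCC(C(=O)OCC[Si](C)(C)C)=C1
F4 | step 7 | 8(14)-ene C7 carboxylic acid | OC(=O)CC1=CCCC[C@H]1[C@@]1(C(=O)OCC[Si](C)(C)C)CCCC(C(=O)OCC[Si](C)(C)C)=C1
F5 | step 8 | silyl ketene acetal of 13 | COC(O[Si](C)(C)C)=CC1=CCCC[C@H]1[C@@]1(C(=O)OCC[Si](C)(C)C)CCCC(C(=O)OCC[Si](C)(C)C)=C1
F6 | step 8 | C4–H tricyclic triester (4β-H) | C1CC[C@@H]2C(=C1)[C@@H](C(=O)OC)[C@H]1[C@]2(C(=O)OCC[Si](C)(C)C)CCC[C@H]1C(=O)OCC[Si](C)(C)C
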